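**Retrosynthetic overview**
– Target ⇒ open-chain γ-hydroxy ketone whose side chain ends in a 2,3,4-trisubstituted furan. The furan is a masked (Z)-keto enal; unmasking and double cyclodehydration close the dihydrofuran (C–O) and the tropone (C–C) in one operation (key step).
– γ-Hydroxy ketone ⇒ spiro γ-lactone acid + laterally lithiated methyl 2-ethyl-4-methylfuran-3-carboxylate (Feist–Benary product of methyl 3-oxopentanoate and chloroacetone).
– Spiro lactone ⇒ 2,2,6-trisubstituted cyclohexanone + methyl acrylate (SmI2 ketyl–olefin coupling sets the spiro centre).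
– Cyclohexanone ⇒ (S)-carvone by hydration, α'-methylation, α'-Michael addition to diethyl methylenemalonate and enone hydrogenation.
– Ring order: cyclohexane (from carvone) → spiro lactone (temporary carrier) and furan (temporary mask, side branch) → dihydrofuran and tropone together in the last step.

Assumption: the target is exactly the stereoisomer of the given SMILES, (5S,8R,9R,10R) in the locants used below: C5 = CH bearing the hydroxyisopropyl group, C8 = CH–CH3, C9 = spiro carbon, C10 = quaternary carbon, C11 = dihydrofuran CH2, t1–t7 = tropone carbons (t1 C=O, t2 C–CO2Me, t3 C–CH3, t4 CH, t5 C–C11, t6 C–O, t7 C–CH3); diethyl methylenemalonate is taken as a commercial stabilised reagent.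

Step 1
Reactants: 1 (S)-(+)-carvone [(5S)-2-methyl-5-(prop-1-en-2-yl)cyclohex-2-en-1-one]
Product: 2 (5S)-5-(2-hydroxypropan-2-yl)-2-methylcyclohex-2-en-1-one
Conditions: 50% aq. H2SO4, 0 °C → rt
Reagents that add atoms: water, O
Why: Acid-catalysed Markovnikov hydration of the 1,1-disubstituted alkene through its tertiary cation leaves the enone and the C5 stereocentre untouched, so the tertiary alcohol of the target is in place before the hydrogenation of step 4.

Step 2
Reactants: 2 (5S)-5-(2-hydroxypropan-2-yl)-2-methylcyclohex-2-en-1-one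
Product: 4 (5S,6R)-5-(2-hydroxypropan-2-yl)-2,6-dimethylcyclohex-2-en-1-one, via dilithium dienolate alkoxide 3 (not isolated)
Conditions: LiN(iPr)2 (2.2 equiv), THF, −78 °C; MeI, −78 → −30 °C; then H2O
Reagents that add atoms: iodomethane, CI
Why: Kinetic α'-deprotonation gives the cross-conjugated dienolate whose C-methylation (enolate alkylation) occurs mainly trans to the bulky alkoxide-bearing group, and the configuration of this new centre does not matter because it is re-enolised in step 3.

Step 3
Reactants: 4 (5S,6R)-5-(2-hydroxypropan-2-yl)-2,6-dimethylcyclohex-2-en-1-one; 5 diethyl 2-methylidenepropanedioate (diethyl methylenemalonate)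
Product: 7 diethyl 2-{[(1R,6S)-6-(2-hydroxypropan-2-yl)-1,3-dimethyl-2-oxocyclohex-3-en-1-yl]methyl}propanedioate, via dilithium dienolate alkoxide 6 (not isolated)
Conditions: LiN(iPr)2 (2.2 equiv), THF, −78 °C; 5 (1.05 equiv), −78 °C, 15 min; AcOH, −78 °C
Reagents that add atoms: none
Why: Michael addition of the tetrasubstituted dienolate to the very electrophilic methylenemalonate takes place on the face anti to the C(CH3)2OLi group, which sets quaternary C10 with its methyl cis and the new arm trans to that group, while the stabilised malonate anion does not close onto the enone in a second Michael addition before the cold quench.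

Step 4
Reactants: 7 diethyl 2-{[(1R,6S)-6-(2-hydroxypropan-2-yl)-1,3-dimethyl-2-oxocyclohex-3-en-1-yl]methyl}propanedioate
Product: 8 diethyl 2-{[(1R,3R,6S)-6-(2-hydroxypropan-2-yl)-1,3-dimethyl-2-oxocyclohexyl]methyl}propanedioate
Conditions: H2 (1 atm), Pd/C (10 wt% Pd on carbon), EtOAc, rt
Reagents that add atoms: none
Why: Heterogeneous catalytic hydrogenation of the enone C=C should deliver hydrogen to the ring face opposite the C10 methyl and the C5 hydroxyisopropyl group, which sets C8 as (R) with its methyl cis to those two groups, and the neutral medium does not epimerise this centre.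

Step 5
Reactants: 8 diethyl 2-{[(1R,3R,6S)-6-(2-hydroxypropan-2-yl)-1,3-dimethyl-2-oxocyclohexyl]methyl}propanedioate; 9 methyl prop-2-enoate (methyl acrylate)
Product: 11 diethyl 2-{[(5R,6R,7S,10R)-7-(2-hydroxypropan-2-yl)-6,10-dimethyl-2-oxo-1-oxaspiro[4.5]decan-6-yl]methyl}propanedioate, via hydroxy ester 10 (not isolated)
Conditions: SmI2 (2.5 equiv), 9 (2 equiv), t-BuOH (2 equiv), THF, −78 → 0 °C
Reagents that add atoms: none
Why: SmI2-mediated ketyl–olefin reductive coupling followed by spontaneous lactonisation forms the C9–C11 bond on the ring face anti to the two α-methyl groups and the hydroxyisopropyl group, which fixes spiro C9 as (R) with its oxygen cis to those groups, and the non-basic conditions leave C8 intact.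

Step 6
Reactants: 11 diethyl 2-{[(5R,6R,7S,10R)-7-(2-hydroxypropan-2-yl)-6,10-dimethyl-2-oxo-1-oxaspiro[4.5]decan-6-yl]methyl}propanedioate
Product: 13 3-[(5R,6R,7S,10R)-7-(2-hydroxypropan-2-yl)-6,10-dimethyl-2-oxo-1-oxaspiro[4.5]decan-6-yl]propanoic acid, via lactone malonic acid 12 (not isolated)
Conditions: LiOH (6 equiv), THF/H2O, 50 °C; 2 M HCl to pH 2; then pyridine, 100 °C
Reagents that add atoms: lithium hydroxide, [Li+].[OH-]
Why: Ester saponification (the lactone opens only by acyl–oxygen cleavage and re-closes on acidification) and thermal decarboxylation of the malonic acid, the endgame of a malonic ester synthesis, reveal the propanoic acid arm without breaking any bond to a stereocentre.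

Step 7
Reactants: 14 methyl 3-oxopentanoate; 15 1-chloropropan-2-one (chloroacetone)
Product: 16 methyl 2-ethyl-4-methylfuran-3-carboxylate
Conditions: pyridine, 50 °C
Reagents that add atoms: none
Why: The Feist–Benary furan synthesis (aldol addition of the β-keto ester carbon to the ketone of chloroacetone, then intramolecular O-alkylation and dehydration) gives the 2,4-dialkylfuran-3-carboxylate regioisomer, a masked (Z)-2-ene-1,4-dicarbonyl unit that holds t7, t1, t2, t3 and t4 in the right order.

Step 8
Reactants: 13 3-[(5R,6R,7S,10R)-7-(2-hydroxypropan-2-yl)-6,10-dimethyl-2-oxo-1-oxaspiro[4.5]decan-6-yl]propanoic acid; 16 methyl 2-ethyl-4-methylfuran-3-carboxylate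
Product: 18 3-[(1R,2R,3R,6S)-2-hydroxy-6-(2-hydroxypropan-2-yl)-2-{4-[3-(methoxycarbonyl)-4-methylfuran-2-yl]-3-oxopentyl}-1,3-dimethylcyclohexyl]propanoic acid (open-chain γ-hydroxy ketone; both epimers at the side-chain CH(CH3)), via lithiated furan ester 17 (not isolated)
Conditions: 16 (2.3 equiv), LiN(iPr)2 (4.6 equiv), THF, −78 °C; then 13, −78 → 0 °C; aq. HCl to pH 3, 0 °C
Reagents that add atoms: none
Why: Lateral lithiation of the 2-ethyl group gives a vinylogous ester enolate that opens the lactone in a Claisen-type acylation (the extra base holds the acid and the alcohols as lithium salts and enolises the product), which leaves the four ring stereocentres untouched and creates only a side-chain CH(CH3) centre that is destroyed in step 9.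

Step 9
Reactants: 18 3-[(1R,2R,3R,6S)-2-hydroxy-6-(2-hydroxypropan-2-yl)-2-{4-[3-(methoxycarbonyl)-4-methylfuran-2-yl]-3-oxopentyl}-1,3-dimethylcyclohexyl]propanoic acid
Product: 21 3-[(1'R,2'R,3'S,6'R)-3'-(2-hydroxypropan-2-yl)-6-(methoxycarbonyl)-2',5,6',8-tetramethyl-7-oxo-3,7-dihydrospiro[cyclohepta[b]furan-2,1'-cyclohexan]-2'-yl]propanoic acid (CNP0448476.2), via furan endoperoxide 19 (not isolated), via keto enal 20 (not isolated)
Conditions: O2, hν (visible), tetraphenylporphyrin (1 mol%), CH2Cl2, −78 °C; Me2S, −78 °C → rt; then TsOH·H2O (0.2 equiv), MeCN/H2O 20:1, 45 °C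
Reagents that add atoms: dioxygen, O=O
Why: Proposed new method: singlet-oxygen [4+2] cycloaddition to the furan and Me2S reduction unmask the (Z)-keto enal 20, in which acid lets the C9 hydroxyl add to the t6 ketone and dehydrate to the cyclic enol ether while enol ether carbon t5 attacks the cis-held aldehyde t4 in an intramolecular aldol condensation whose dehydration is driven by tropone aromaticity (the competing five-membered aldol through t7 cannot dehydrate and is reversible), so the dihydrofuran and tropone rings close in one operation without ionising the C9–O bond or touching C5, C8, C9 or C10; the closest known reaction types are furan photooxygenation to cis-enediones, acid-catalysed cyclodehydration of γ-hydroxy 1,3-diketones to 2-alkylidene tetrahydrofurans and aldol-condensation syntheses of tropones from dicarbonyl compounds.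

**Compound list**
1 | (S)-(+)-carvone; (5S)-2-methyl-5-(prop-1-en-2-yl)cyclohex-2-en-1-one | CC1=CC[C@H](C(C)=C)CC1=O | starting material
2 | (5S)-5-(2-hydroxypropan-2-yl)-2-methylcyclohex-2-en-1-one | CC1=CC[C@H](C(C)(C)O)CC1=O | intermediate
3 | dilithium (3S)-6-methyl-3-(2-oxidopropan-2-yl)cyclohexa-1,5-dien-1-olate (dienolate alkoxide of 2) | [Li+].[Li+].CC1=CC[C@H](C(C)(C)[O-])C=C1[O-] | intermediate
4 | (5S,6R)-5-(2-hydroxypropan-2-yl)-2,6-dimethylcyclohex-2-en-1-one (major trans epimer) | CC1=CC[C@H](C(C)(C)O)[C@@H](C)C1=O | intermediate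
5 | diethyl 2-methylidenepropanedioate (diethyl methylenemalonate) | C=C(C(=O)OCC)C(=O)OCC | starting material
6 | dilithium (3S)-2,6-dimethyl-3-(2-oxidopropan-2-yl)cyclohexa-1,5-dien-1-olate (dienolate alkoxide of 4) | [Li+].[Li+].CC1=CC[C@H](C(C)(C)[O-])C(C)=C1[O-] | intermediate
7 | diethyl 2-{[(1R,6S)-6-(2-hydroxypropan-2-yl)-1,3-dimethyl-2-oxocyclohex-3-en-1-yl]methyl}propanedioate | O=C1C(C)=CC[C@H](C(C)(C)O)[C@@]1(C)CC(C(=O)OCC)C(=O)OCC | intermediate
8 | diethyl 2-{[(1R,3R,6S)-6-(2-hydroxypropan-2-yl)-1,3-dimethyl-2-oxocyclohexyl]methyl}propanedioate | O=C1[C@H](C)CC[C@H](C(C)(C)O)[C@@]1(C)CC(C(=O)OCC)C(=O)OCC | intermediate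
9 | methyl prop-2-enoate (methyl acrylate) | C=CC(=O)OC | starting material
10 | diethyl 2-{[(1R,2R,3R,6S)-2-hydroxy-6-(2-hydroxypropan-2-yl)-2-(3-methoxy-3-oxopropyl)-1,3-dimethylcyclohexyl]methyl}propanedioate (hydroxy ester) | O[C@]1(CCC(=O)OC)[C@H](C)CC[C@H](C(C)(C)O)[C@@]1(C)CC(C(=O)OCC)C(=O)OCC | intermediate
11 | diethyl 2-{[(5R,6R,7S,10R)-7-(2-hydroxypropan-2-yl)-6,10-dimethyl-2-oxo-1-oxaspiro[4.5]decan-6-yl]methyl}propanedioate | O=C2O[C@]1(CC2)[C@H](C)CC[C@H](C(C)(C)O)[C@@]1(C)CC(C(=O)OCC)C(=O)OCC | intermediate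
12 | 2-{[(5R,6R,7S,10R)-7-(2-hydroxypropan-2-yl)-6,10-dimethyl-2-oxo-1-oxaspiro[4.5]decan-6-yl]methyl}propanedioic acid | O=C2O[C@]1(CC2)[C@H](C)CC[C@H](C(C)(C)O)[C@@]1(C)CC(C(=O)O)C(=O)O | intermediate
13 | 3-[(5R,6R,7S,10R)-7-(2-hydroxypropan-2-yl)-6,10-dimethyl-2-oxo-1-oxaspiro[4.5]decan-6-yl]propanoic acid | O=C2O[C@]1(CC2)[C@H](C)CC[C@H](C(C)(C)O)[C@@]1(C)CCC(=O)O | intermediate
14 | methyl 3-oxopentanoate | CCC(=O)CC(=O)OC | starting material
15 | 1-chloropropan-2-one (chloroacetone) | CC(=O)CCl | starting material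
16 | methyl 2-ethyl-4-methylfuran-3-carboxylate | CCc1occ(C)c1C(=O)OC | intermediate
17 | lithium (2-ethylidene-4-methylfuran-3(2H)-ylidene)(methoxy)methanolate (laterally lithiated 16) | [Li+].CC=C1OC=C(C)C1=C([O-])OC | intermediate
18 | 3-[(1R,2R,3R,6S)-2-hydroxy-6-(2-hydroxypropan-2-yl)-2-{4-[3-(methoxycarbonyl)-4-methylfuran-2-yl]-3-oxopentyl}-1,3-dimethylcyclohexyl]propanoic acid (both epimers at pentyl C4) | O[C@]1(CCC(=O)C(C)c2occ(C)c2C(=O)OC)[C@H](C)CC[C@H](C(C)(C)O)[C@@]1(C)CCC(=O)O | intermediate
19 | 3-[(1R,2R,3R,6S)-2-hydroxy-6-(2-hydroxypropan-2-yl)-2-{4-[6-(methoxycarbonyl)-5-methyl-2,3,7-trioxabicyclo[2.2.1]hept-5-en-1-yl]-3-oxopentyl}-1,3-dimethylcyclohexyl]propanoic acid (furan endoperoxide) | O[C@]1(CCC(=O)C(C)C23OOC(O2)C(C)=C3C(=O)OC)[C@H](C)CC[C@H](C(C)(C)O)[C@@]1(C)CCC(=O)O | intermediate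
20 | 3-[(1R,2R,3R,6S)-2-hydroxy-6-(2-hydroxypropan-2-yl)-2-[(6E)-6-(methoxycarbonyl)-4,7-dimethyl-3,5,8-trioxooct-6-en-1-yl]-1,3-dimethylcyclohexyl]propanoic acid (keto enal; ketone and aldehyde cis on the alkene) | O[C@]1(CCC(=O)C(C)C(=O)/C(C(=O)OC)=C(C)\C=O)[C@H](C)CC[C@H](C(C)(C)O)[C@@]1(C)CCC(=O)O | intermediate
21 | 3-[(1'R,2'R,3'S,6'R)-3'-(2-hydroxypropan-2-yl)-6-(methoxycarbonyl)-2',5,6',8-tetramethyl-7-oxo-3,7-dihydrospiro[cyclohepta[b]furan-2,1'-cyclohexan]-2'-yl]propanoic acid (CNP0448476.2) | COC(=O)c1c(C)cc2c(c(C)c1=O)O[C@]1(C2)[C@H](C)CC[C@H](C(C)(C)O)[C@@]1(C)CCC(=O)O | target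

**Step count**
Total: 9 steps. Longest linear sequence: 8 steps from (S)-carvone (steps 1–6, 8, 9); step 7 is a one-step side branch.

**Steps most likely to fail, each with one fallback**

Step 9 is the least precedented operation. The endoperoxide may break down along other paths, or the keto enal may stall in the reversible five-membered aldol product or in hemiacetal forms. Fallback: start from 18 and oxidise the furan by Clauson-Kaas methoxylation (Br2, MeOH, KOAc, −40 °C, or anodically in MeOH/NH4Br). This gives the isolable bis(methyl acetal) 3-[(1R,2R,3R,6S)-2-{4-[2,5-dimethoxy-3-(methoxycarbonyl)-4-methyl-2,5-dihydrofuran-2-yl]-3-oxopentyl}-2-hydroxy-6-(2-hydroxypropan-2-yl)-1,3-dimethylcyclohexyl]propanoic acid F1. After purification it is hydrolysed and cyclised with TsOH·H2O in wet MeCN (keto enal 20 forms again in the flask), free of peroxide and sulfide by-products, and the route is rejoined at 21.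

Step 4 carries the stereochemical risk. The two half-chair conformers of 7 shield opposite faces to different degrees, so the facial selectivity at C8 may be modest, and the two C8 epimers of 8 are close in energy, so equilibration would not correct it. Fallback: start from 7 and run a conjugate hydrosilylation (Et3SiH, RhCl(PPh3)3 cat., benzene, 50 °C) to the regio-defined silyl enol ether diethyl 2-{[(1R,6S)-6-(2-hydroxypropan-2-yl)-1,3-dimethyl-2-[(triethylsilyl)oxy]cyclohex-2-en-1-yl]methyl}propanedioate F2. Kinetic protodesilylation (HF·pyridine, THF, −40 °C) then sets C8 by proton delivery, where the size of the proton donor can be tuned, and the route is rejoined at 8.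

Step 8 may give low conversion. The lactone is flanked by a fully substituted carbon and is enolisable, so proton transfer to 17 competes with acylation. Fallback: start from 13 and open the lactone with Me(MeO)NH·HCl/AlMe3 (CH2Cl2, 0 °C → rt) to the Weinreb amide 3-[(1R,2R,3R,6S)-2-hydroxy-6-(2-hydroxypropan-2-yl)-2-{3-[methoxy(methyl)amino]-3-oxopropyl}-1,3-dimethylcyclohexyl]propanoic acid F3. Its lithium salt is treated with 17 at −78 °C; the chelated adduct collapses to the ketone only on work-up, and the route is rejoined at 18.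

**Further compounds**
F1 | step 9 | 3-[(1R,2R,3R,6S)-2-{4-[2,5-dimethoxy-3-(methoxycarbonyl)-4-methyl-2,5-dihydrofuran-2-yl]-3-oxopentyl}-2-hydroxy-6-(2-hydroxypropan-2-yl)-1,3-dimethylcyclohexyl]propanoic acid | O[C@]1(CCC(=O)C(C)C2(OC)OC(OC)C(C)=C2C(=O)OC)[C@H](C)CC[C@H](C(C)(C)O)[C@@]1(C)CCC(=O)O
F2 | step 4 | diethyl 2-{[(1R,6S)-6-(2-hydroxypropan-2-yl)-1,3-dimethyl-2-[(triethylsilyl)oxy]cyclohex-2-en-1-yl]methyl}propanedioate | CC[Si](CC)(CC)OC1=C(C)CC[C@H](C(C)(C)O)[C@@]1(C)CC(C(=O)OCC)C(=O)OCC
F3 | step 8 | 3-[(1R,2R,3R,6S)-2-hydroxy-6-(2-hydroxypropan-2-yl)-2-{3-[methoxy(methyl)amino]-3-oxopropyl}-1,3-dimethylcyclohexyl]propanoic acid | O[C@]1(CCC(=O)N(C)OC)[C@H](C)CC[C@H](C(C)(C)O)[C@@]1(C)CCC(=O)O
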